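In a one-step world substrate becomes product and the tally ends at 100%, but the amber flask stands at 73.5% product after 40.0 h, with substrate at 0%.

| flask | substrate | free catalyst | temperature | remark | time |
|---|---|---|---|---|---|
| amber | 0.91 M | 1.8 mM | 40 °C | the very flask that is asked about, followed so far |  |
| ochre | 0.91 M | 1.8 mM | 35 °C | run made earlier |  |
| flask | 0.91 M | 1.8 mM | 40 °C |  | 40 h |

| run | time / h | product / % | substrate / % |
|---|---|---|---|
| amber | 3.00 | 60.1 | 0 |
| amber | 5.00 | 65.5 | 0.6 |
| amber | 8.00 | 70.2 | 0 |
| amber | 15.0 | 69.2 | 0 |
| amber | 25.0 | 73.9 | 0 |
| amber | 40.0 | 73.5 | 0 |
| ochre | 3.00 | 54.1 | 0.1 |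
| ochre | 5.00 | 62.1 | 0.7 |
| ochre | 8.00 | 72.0 | 0 |
| ochre | 15.0 | 70.3 | 0 |
| ochre | 25.0 | 74.7 | 0 |
| ochre | 40.0 | 74.2 | 0 |

(readings scatter by 1 percentage point)

- product that was removed still counts
- steps that have been proposed: substrate -> intermediate; free catalyst + intermediate -> free catalyst + product; 2 free catalyst -> spent catalyst; 2 free catalyst <-> resting dimer
- additions bring no volume worth counting

- birch: at 40 h take out 90% of the product then present, then wait 40 h
- ash: at 40 h add free catalyst, 100% of the amount charged, then wait 40 h
- alder: at 40 h raise the temperature by 15 K, then wait 40 h
- elm: change nothing and wait 40 h more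

- product, in percent of the substrate first charged, at 40 h
- which option adds most product ("none" when 2 percentage points or less is all one gets) (birch / ash / alder / elm / none)
- product present, with what was taken out counted in, in percent of the substrate first charged, after birch
- product present, with what was taken out counted in, in percent of the substrate first charged, after alder

The remainder in the amber flask, 26.5%, stands as intermediate, and this is the leave-share, the part of the intermediate that one charge of free catalyst leaves unturned. Counted in turnovers, each free catalyst charged in amber has made 372 product. The ochre flask, run cooler, ends at 74.2%, level with amber within the scatter of 1 percentage point.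

Two extreme flasks bound what a second dose does in amber. In the counter flask a catalyst owns a fixed number of turnovers, so the dose brings another 73.5% of the charge, more than the 26.5% of intermediate present, and product stops at 100%. In the clock flask a catalyst owns a fixed working time and its turnovers per hour follow [intermediate], the pseudo-first-order habit, so the dose removes the same share as the first did. The leave-share then applies twice and leaves 7.02% intermediate, which means 93.0% product and a gain of 19 points. The proposed loss steps of free catalyst contain no intermediate, so amber is reckoned here at the clock end, with 73.5% for now and ash as best. No proposed step consumes product or runs back from it, so birch is reckoned to follow elm, near the 2 points margin. Alder is reckoned to stay near them too, given how close ochre and amber end.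

The forecast gives 73.8% now, ash as best, 75.5% after birch and 78% after alder, with “Fresh catalyst restarts conversion, reaching about 92 %”.

The flask gives 72.9% at 40 h, and ash adds 20 points, against the reckoned 19 points; birch adds 1.3 points and ends at 74.2%, alder adds 1.9 points and ends at 74.8%, and elm adds 1.3 points.

    substrate → intermediate (k = 0.00230 s⁻¹, Ea = 88.0 kJ mol⁻¹)
    free catalyst + intermediate → free catalyst + product (k = 1.10 L mol⁻¹ s⁻¹, Ea = 37.0 kJ mol⁻¹)
    2 free catalyst → spent catalyst (k = 9.30 L mol⁻¹ s⁻¹, Ea = 39.0 kJ mol⁻¹)
    2 free catalyst ⇌ resting dimer, settled at all times (K = 24000 L mol⁻¹, ΔH = −30.0 kJ mol⁻¹)
    (constants at 40 °C)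

The neighbour flask takes 0.0031 M free catalyst at the start, 1.72 doses at once, and the leave-share raised to that power gives 10.2% intermediate. That neighbour flask holds 19.4% intermediate and 80.6% product, and each free catalyst charged in it made 236 product, against 372 in amber.

The earlier runs and the new flask come from a simulation with made-up constants; the scatter is artificial.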